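**Overview**

- Atom labels: lactone C12(=O)–C11(=C13H2)–C7–C6–O; C6 bears C5H=C4(CH3)–C3H2–OAc; C7 bears C8 (methacrylate), which continues as C9H2–C10(CH3)=C1H–C2H2–OH.
- Enabling feature: the ring oxygen on C6 and the acetate oxygen on C3 flank the E C5=C4 bond in a 1,4 relation, and the C12 carboxyl lies three atoms from C6. The only ring, the α-methylene-γ-lactone, and the allylic acetate are therefore the two ends of one oxidative 1,4-addition to a C6=C5–C4=C3 isoprenyl diene.
- Retrosynthetic cuts, in order: O–Si at C2; C6–O(ring) together with C3–OAc (key step); the tert-butyl ester and the O8–acyl bond; C7–C8 (allylboration); C13–B with the C7 acetate (SN2′ borylation); C7–C11 (Morita–Baylis–Hillman); C5=C6 (Wittig).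
- Forward: the chain is joined C5=C6, then C7–C11, then C7–C8 (convergent union with the C8–C2 aldehyde). O8 is acylated, the acid is unmasked, and the single ring closes last through C6–O.
- Stereochemistry: C7 and C8 arise together in the chair allylboration (syn from the boronate geometry, absolute sense from the chiral phosphoric acid). C6 is relayed from C7 as the trans lactone in the key step. The C10=C1 geometry is bought and the C5=C4 geometry follows from the syn π-allylpalladium intermediate.

Key step: step 10

Remark: the E isomer of enynol 8 is taken to be purchasable as such, and the facial sense assigned to the phosphoric acid in step 7 rests on analogy and is to be verified on the first run (the antipodal acid is used if it proves reversed).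

**Route**

Step 1
Reactants: 1 methacrolein (2-methylprop-2-enal); 2 (triphenylphosphoranylidene)acetaldehyde
Product: 3 (2E)-4-methylpenta-2,4-dienal
Conditions: 1 (3 equiv), 2 (1 equiv), BHT (trace), THF, 65 °C, sealed vessel; pentane trituration, bulb-to-bulb distillation, used promptly
Reagents that add atoms: none
Why: Wittig olefination with a formyl-stabilised ylide is reliably E-selective, and the excess of the more electrophilic methacrolein should keep the less reactive, more conjugated dienal from being homologated a second time.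

Step 2
Reactants: 3 (2E)-4-methylpenta-2,4-dienal; 4 tert-butyl acrylate
Product: 5 tert-butyl (4E)-3-hydroxy-6-methyl-2-methylidenehepta-4,6-dienoate (racemic)
Conditions: 4 (3 equiv), DABCO (1 equiv), 1,4-dioxane/H2O 1:1, rt, 2–4 d
Reagents that add atoms: none
Why: Morita–Baylis–Hillman reaction, in which the amine–acrylate zwitterion adds 1,2 to the unhindered dienal and forms C7–C11, aqueous dioxane compensating for the sluggish tert-butyl acrylate; the carbinol centre may stay racemic because step 4 erases it.

Step 3
Reactants: 5 tert-butyl (4E)-3-hydroxy-6-methyl-2-methylidenehepta-4,6-dienoate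
Product: 6 tert-butyl (4E)-3-acetoxy-6-methyl-2-methylidenehepta-4,6-dienoate (racemic)
Conditions: Ac2O, pyridine, DMAP (5 mol %), CH2Cl2, 0 °C
Reagents that add atoms: acetic anhydride, CC(=O)OC(C)=O
Why: DMAP-catalysed acetylation of a secondary allylic alcohol, run cold and stopped at full conversion so that the doubly allylic acetate does not undergo allylic transposition.

Step 4
Reactants: 6 tert-butyl (4E)-3-acetoxy-6-methyl-2-methylidenehepta-4,6-dienoate
Product: 7 tert-butyl (2E,4E)-6-methyl-2-[(4,4,5,5-tetramethyl-1,3,2-dioxaborolan-2-yl)methyl]hepta-2,4,6-trienoate (dienyl group cis to CH2B)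
Conditions: B2pin2 (1.05 equiv), CuCl (10 mol %), KOAc (1.2 equiv), DMF, rt, no protic additive
Reagents that add atoms: bis(pinacolato)diboron, CC1(C)OB(OC1(C)C)B1OC(C)(C)C(C)(C)O1
Why: Copper-catalysed SN2′ borylation of a Morita–Baylis–Hillman acetate, in which the boryl–copper species adds to the acrylate terminus C13 and the copper enolate expels the C7 acetate, the elimination placing the dienyl group trans to the ester and hence cis to CH2B, as is usual for ester-derived acetates.

Step 5
Reactants: 8 (2E)-3-methylpent-2-en-4-yn-1-ol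
Product: 9 tert-butyl{[(2E)-3-methylpent-2-en-4-yn-1-yl]oxy}diphenylsilane
Conditions: TBDPSCl, imidazole, CH2Cl2, 0 °C → rt
Reagents that add atoms: tert-butyl(chloro)diphenylsilane, CC(C)(C)[Si](Cl)(c1ccccc1)c1ccccc1
Why: Standard silylation of a primary allylic alcohol, the tert-butyldiphenylsilyl ether being chosen because it should survive the borane, the silyl triflate and the acetic acid of later steps and fall only to fluoride.

Step 6
Reactants: 9 tert-butyl{[(2E)-3-methylpent-2-en-4-yn-1-yl]oxy}diphenylsilane
Product: 11 (3E)-5-[(tert-butyldiphenylsilyl)oxy]-3-methylpent-3-enal, via dienylborane 10 (not isolated)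
Conditions: Cy2BH (1.05 equiv; from BH3·SMe2 and cyclohexene, THF, 0 °C), THF, 0 °C → rt; then 30 % H2O2, pH 7 phosphate buffer (NaH2PO4/Na2HPO4), 0 °C; used crude at once
Reagents that add atoms: hydrogen peroxide, OO
Why: Alkyne hydroboration–oxidation, in which the bulky dialkylborane adds once, anti-Markovnikov, to the terminal alkyne and ignores the trisubstituted alkene, and buffered oxidation releases a dienol that ketonises by α-protonation to the β,γ-unsaturated aldehyde with the purchased E alkene untouched.

Step 7
Reactants: 7 tert-butyl (2E,4E)-6-methyl-2-[(4,4,5,5-tetramethyl-1,3,2-dioxaborolan-2-yl)methyl]hepta-2,4,6-trienoate; 11 (3E)-5-[(tert-butyldiphenylsilyl)oxy]-3-methylpent-3-enal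
Product: 13 tert-butyl (3R,4R,6E)-8-[(tert-butyldiphenylsilyl)oxy]-4-hydroxy-6-methyl-2-methylidene-3-[(1E)-3-methylbuta-1,3-dien-1-yl]oct-6-enoate, via pinacol borate 12 (not isolated)
Conditions: 11 (1.3 equiv), (S)-TRIP [(S)-3,3′-bis(2,4,6-triisopropylphenyl)-1,1′-binaphthyl-2,2′-diyl hydrogen phosphate] (10 mol %), 4 Å MS, toluene, −20 °C → rt; aq NaHCO3 work-up
Reagents that add atoms: none
Why: Proposed new method: the chiral phosphoric acid is expected to hydrogen-bond to the pseudo-axial boronate oxygen and to the formyl C–H inside the closed Zimmerman–Traxler chair, which should raise the electrophilicity of boron enough to overcome the low reactivity of the ester-substituted allylboronate (a class so far accelerated by Sc(OTf)3 and triflic acid) and shield one aldehyde face, so that C7–C8 forms with allyl transposition to C11=C13, the dienyl group cis to CH2B sitting axial and giving the syn (7R,8R) adduct by si-face attack, while the bulky tert-butyl ester keeps O8 from lactonising onto C12; the closest known reaction type is the phosphoric acid-catalysed enantioselective allyl- and crotylboration of aldehydes with pinacol boronates.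

Step 8
Reactants: 13 tert-butyl (3R,4R,6E)-8-[(tert-butyldiphenylsilyl)oxy]-4-hydroxy-6-methyl-2-methylidene-3-[(1E)-3-methylbuta-1,3-dien-1-yl]oct-6-enoate; 14 methacrylic anhydride
Product: 15 tert-butyl (3R,4R,6E)-8-[(tert-butyldiphenylsilyl)oxy]-6-methyl-2-methylidene-3-[(1E)-3-methylbuta-1,3-dien-1-yl]-4-[(2-methylprop-2-enoyl)oxy]oct-6-enoate
Conditions: 14 (2 equiv), DMAP (0.2 equiv), iPr2NEt (3 equiv), CH2Cl2, 0 °C → rt
Reagents that add atoms: none
Why: DMAP-catalysed acylation of the hindered secondary alcohol with the anhydride, under amine conditions too mild to deprotonate the doubly allylic C7–H, and with retention at C8 because the C8–O bond is not broken.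

Step 9
Reactants: 15 tert-butyl (3R,4R,6E)-8-[(tert-butyldiphenylsilyl)oxy]-6-methyl-2-methylidene-3-[(1E)-3-methylbuta-1,3-dien-1-yl]-4-[(2-methylprop-2-enoyl)oxy]oct-6-enoate
Product: 17 (3R,4R,6E)-8-[(tert-butyldiphenylsilyl)oxy]-6-methyl-2-methylidene-3-[(1E)-3-methylbuta-1,3-dien-1-yl]-4-[(2-methylprop-2-enoyl)oxy]oct-6-enoic acid, via trimethylsilyl ester 16 (not isolated)
Conditions: TMSOTf (3 equiv), 2,6-lutidine (5 equiv), CH2Cl2, 0 °C; then pH 5 aqueous buffer
Reagents that add atoms: none
Why: Silyl triflate-mediated tert-butyl ester cleavage, in which O-silylation of the ester carbonyl and loss of the tert-butyl group as isobutene give the silyl ester that is hydrolysed on work-up, the lutidine keeping the medium free of protic acid so that the diene, the silyl ether and the methacrylate should remain intact.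

Step 10
Reactants: 17 (3R,4R,6E)-8-[(tert-butyldiphenylsilyl)oxy]-6-methyl-2-methylidene-3-[(1E)-3-methylbuta-1,3-dien-1-yl]-4-[(2-methylprop-2-enoyl)oxy]oct-6-enoic acid
Product: 18 (1R,3E)-1-[(2R,3R)-2-[(1E)-3-(acetyloxy)-2-methylprop-1-en-1-yl]-4-methylidene-5-oxooxolan-3-yl]-5-[(tert-butyldiphenylsilyl)oxy]-3-methylpent-3-en-1-yl 2-methylprop-2-enoate
Conditions: Pd(OAc)2 (10 mol %), p-benzoquinone (20 mol %), MnO2 (1.5 equiv), LiOAc (2 equiv), acetone/AcOH 4:1, rt, chloride-free, 17 added slowly
Reagents that add atoms: acetic acid, CC(=O)O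
Why: Proposed new method: divalent palladium should complex the electron-rich isoprenyl diene rather than the two electron-poor acrylic alkenes or the hindered trisubstituted one, the C12 carboxylate then adds to C6 on the face opposite the metal to give a π-allylpalladium spanning C5–C4–C3, quinone coordination triggers acetate delivery to C3, and the zerovalent palladium released is returned to the divalent state by the quinone/MnO2 couple; the closest known reaction types are the palladium/benzoquinone 1,4-acetoxylactonisation of cyclic dienyl acetic acids and the intermolecular 1,4-diacetoxylation of acyclic dienes such as isoprene. The only ring, the α-methylene-γ-lactone, closes in a 5-exo-trig mode through the C6–O bond. The new stereocentre C6 is controlled by C7, whose branched C8 substituent should force the C5 side chain trans to it, and because oxypalladation is reversible in acetic acid the more stable trans-4,5-disubstituted lactone is expected to prevail. The step needs 1,4- over 1,2-regioselectivity, secured by the unsubstituted primary C3 terminus against the secondary, lactone-flanked C5, and E geometry, secured by the syn position of the C6 substituent on the allyl unit. C3 is not stereogenic, so the cis or trans course of acetate delivery is immaterial, and the reverse order of events (acetate first at C3, carboxylate second at C6) leads to the same product. The methacrylate already on O8 excludes a competing lactone, and keeping the quinone catalytic should suppress its Diels–Alder addition to the diene.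

Step 11
Reactants: 18 (1R,3E)-1-[(2R,3R)-2-[(1E)-3-(acetyloxy)-2-methylprop-1-en-1-yl]-4-methylidene-5-oxooxolan-3-yl]-5-[(tert-butyldiphenylsilyl)oxy]-3-methylpent-3-en-1-yl 2-methylprop-2-enoate
Product: 19 (1R,3E)-1-[(2R,3R)-2-[(1E)-3-(acetyloxy)-2-methylprop-1-en-1-yl]-4-methylidene-5-oxooxolan-3-yl]-5-hydroxy-3-methylpent-3-en-1-yl 2-methylprop-2-enoate (CNP0323189.1)
Conditions: HF·pyridine, pyridine, THF, 0 °C → rt
Reagents that add atoms: none
Why: Fluoride-mediated desilylation under buffered, weakly acidic conditions, which generates no alkoxide and so should cause neither acyl migration nor conjugate addition to the methylene lactone or the methacrylate.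

**Compound list**

1 | methacrolein | C=C(C)C=O | starting material
2 | (triphenylphosphoranylidene)acetaldehyde | O=CC=P(c1ccccc1)(c1ccccc1)c1ccccc1 | starting material
3 | (2E)-4-methylpenta-2,4-dienal | C=C(C)/C=C/C=O | intermediate
4 | tert-butyl acrylate | C=CC(=O)OC(C)(C)C | starting material
5 | tert-butyl (4E)-3-hydroxy-6-methyl-2-methylidenehepta-4,6-dienoate (racemic) | C=C(C)/C=C/C(O)C(=C)C(=O)OC(C)(C)C | intermediate
6 | tert-butyl (4E)-3-acetoxy-6-methyl-2-methylidenehepta-4,6-dienoate (racemic) | C=C(C)/C=C/C(OC(C)=O)C(=C)C(=O)OC(C)(C)C | intermediate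
7 | tert-butyl (2E,4E)-6-methyl-2-[(4,4,5,5-tetramethyl-1,3,2-dioxaborolan-2-yl)methyl]hepta-2,4,6-trienoate | CC1(C)OB(C/C(C(=O)OC(C)(C)C)=C\C=C\C(C)=C)OC1(C)C | intermediate
8 | (2E)-3-methylpent-2-en-4-yn-1-ol | C#C/C(C)=C/CO | starting material
9 | tert-butyl{[(2E)-3-methylpent-2-en-4-yn-1-yl]oxy}diphenylsilane | C#C/C(C)=C/CO[Si](c1ccccc1)(c1ccccc1)C(C)(C)C | intermediate
10 | dicyclohexyl{(1E,3E)-5-[(tert-butyldiphenylsilyl)oxy]-3-methylpenta-1,3-dien-1-yl}borane | C1CCCCC1B(/C=C/C(C)=C/CO[Si](c2ccccc2)(c2ccccc2)C(C)(C)C)C1CCCCC1 | intermediate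
11 | (3E)-5-[(tert-butyldiphenylsilyl)oxy]-3-methylpent-3-enal | O=CC/C(C)=C/CO[Si](c1ccccc1)(c1ccccc1)C(C)(C)C | intermediate
12 | tert-butyl (3R,4R,6E)-8-[(tert-butyldiphenylsilyl)oxy]-6-methyl-2-methylidene-3-[(1E)-3-methylbuta-1,3-dien-1-yl]-4-[(4,4,5,5-tetramethyl-1,3,2-dioxaborolan-2-yl)oxy]oct-6-enoate | CC1(C)OB(O[C@H](C/C(C)=C/CO[Si](c2ccccc2)(c2ccccc2)C(C)(C)C)[C@@H](C(=C)C(=O)OC(C)(C)C)/C=C/C(C)=C)OC1(C)C | intermediate
13 | tert-butyl (3R,4R,6E)-8-[(tert-butyldiphenylsilyl)oxy]-4-hydroxy-6-methyl-2-methylidene-3-[(1E)-3-methylbuta-1,3-dien-1-yl]oct-6-enoate | O[C@H](C/C(C)=C/CO[Si](c1ccccc1)(c1ccccc1)C(C)(C)C)[C@@H](C(=C)C(=O)OC(C)(C)C)/C=C/C(C)=C | intermediate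
14 | methacrylic anhydride | C=C(C)C(=O)OC(=O)C(C)=C | starting material
15 | tert-butyl (3R,4R,6E)-8-[(tert-butyldiphenylsilyl)oxy]-6-methyl-2-methylidene-3-[(1E)-3-methylbuta-1,3-dien-1-yl]-4-[(2-methylprop-2-enoyl)oxy]oct-6-enoate | C=C(C)C(=O)O[C@H](C/C(C)=C/CO[Si](c1ccccc1)(c1ccccc1)C(C)(C)C)[C@@H](C(=C)C(=O)OC(C)(C)C)/C=C/C(C)=C | intermediate
16 | trimethylsilyl (3R,4R,6E)-8-[(tert-butyldiphenylsilyl)oxy]-6-methyl-2-methylidene-3-[(1E)-3-methylbuta-1,3-dien-1-yl]-4-[(2-methylprop-2-enoyl)oxy]oct-6-enoate | C=C(C)C(=O)O[C@H](C/C(C)=C/CO[Si](c1ccccc1)(c1ccccc1)C(C)(C)C)[C@@H](C(=C)C(=O)O[Si](C)(C)C)/C=C/C(C)=C | intermediate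
17 | (3R,4R,6E)-8-[(tert-butyldiphenylsilyl)oxy]-6-methyl-2-methylidene-3-[(1E)-3-methylbuta-1,3-dien-1-yl]-4-[(2-methylprop-2-enoyl)oxy]oct-6-enoic acid | C=C(C)C(=O)O[C@H](C/C(C)=C/CO[Si](c1ccccc1)(c1ccccc1)C(C)(C)C)[C@@H](C(=C)C(=O)O)/C=C/C(C)=C | intermediate
18 | (1R,3E)-1-[(2R,3R)-2-[(1E)-3-(acetyloxy)-2-methylprop-1-en-1-yl]-4-methylidene-5-oxooxolan-3-yl]-5-[(tert-butyldiphenylsilyl)oxy]-3-methylpent-3-en-1-yl 2-methylprop-2-enoate | C=C(C)C(=O)O[C@H](C/C(C)=C/CO[Si](c2ccccc2)(c2ccccc2)C(C)(C)C)[C@H]1C(=C)C(=O)O[C@@H]1/C=C(\C)COC(C)=O | intermediate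
19 | (1R,3E)-1-[(2R,3R)-2-[(1E)-3-(acetyloxy)-2-methylprop-1-en-1-yl]-4-methylidene-5-oxooxolan-3-yl]-5-hydroxy-3-methylpent-3-en-1-yl 2-methylprop-2-enoate (CNP0323189.1) | C=C(C)C(=O)O[C@H](C/C(C)=C/CO)[C@H]1C(=C)C(=O)O[C@@H]1/C=C(\C)COC(C)=O | target

**Step count and risks**

Total step count: 11. Longest linear sequence: 9 steps (steps 1, 2, 3, 4, 7, 8, 9, 10, 11, from methacrolein); the aldehyde branch (steps 5 and 6) joins at step 7.

Steps most likely to fail:

1. Step 10 (labelled). What may go wrong: incomplete facial control at C6 so that cis lactone leaks through; acetate capture at C5 instead of C3; loss of the diene by cycloaddition with the quinone; or palladation of the doubly allylic C7–H. The fallback uses known halolactonisation and allylic substitution chemistry. It sets out from 17: iodine in acetonitrile at 0 °C, base-free so that the iodolactonisation equilibrates to the trans lactone, should close the same C6–O bond. The first-formed allylic iodides are expected to converge by 1,3-shift on the primary iodide (1R,3E)-5-[(tert-butyldiphenylsilyl)oxy]-1-[(2R,3R)-2-[(1E)-3-iodo-2-methylprop-1-en-1-yl]-4-methylidene-5-oxooxolan-3-yl]-3-methylpent-3-en-1-yl 2-methylprop-2-enoate F1. Displacement of iodide with CsOAc in DMF at rt then gives the allylic acetate and returns to the route at 18.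

2. Step 7 (labelled). What may go wrong: the phosphoric acid may not accelerate the electron-poor boronate enough, giving slow conversion, erosion of enantioselectivity by the uncatalysed pathway, and drift of the β,γ-unsaturated aldehyde into conjugation during long reaction times. The fallback uses the known Lewis acid-catalysed allylboration of 2-alkoxycarbonyl allylboronates followed by resolution. It sets out from 7 and 11: Sc(OTf)3 (10 mol %) in CH2Cl2 at −78 → 0 °C should give the syn adduct stereospecifically but as a racemate, that is 12 together with its mirror image, the (3S,4S) pinacol borate F2. After hydrolysis this gives 13 together with its enantiomer, tert-butyl (3S,4S,6E)-8-[(tert-butyldiphenylsilyl)oxy]-4-hydroxy-6-methyl-2-methylidene-3-[(1E)-3-methylbuta-1,3-dien-1-yl]oct-6-enoate F3. Preparative chromatography on a chiral stationary phase separates the enantiomers and returns to the route at 13.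

3. Step 2. What may go wrong: slow turnover of the amine catalyst with the hindered acrylate, during which the volatile dienal polymerises, dimerises or suffers conjugate addition. The fallback replaces the amine-catalysed addition with a hydroalumination–addition sequence. It sets out from 3: tert-butyl propiolate is treated with iBu2AlH and N-methylmorpholine N-oxide in THF at 0 °C to give [1-(tert-butoxycarbonyl)ethenyl]bis(2-methylpropyl)alumane F4, which should add 1,2 to 3. The resulting diisobutylaluminium alkoxide of tert-butyl (4E)-3-hydroxy-6-methyl-2-methylidenehepta-4,6-dienoate F5 is hydrolysed with aqueous potassium sodium tartrate (KNaC4H4O6) and returns to the route at 5.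

**Further compounds**

F1 | step 10 | (1R,3E)-5-[(tert-butyldiphenylsilyl)oxy]-1-[(2R,3R)-2-[(1E)-3-iodo-2-methylprop-1-en-1-yl]-4-methylidene-5-oxooxolan-3-yl]-3-methylpent-3-en-1-yl 2-methylprop-2-enoate | C=C(C)C(=O)O[C@H](C/C(C)=C/CO[Si](c2ccccc2)(c2ccccc2)C(C)(C)C)[C@H]1C(=C)C(=O)O[C@@H]1/C=C(\C)CI
F2 | step 7 | tert-butyl (3S,4S,6E)-8-[(tert-butyldiphenylsilyl)oxy]-6-methyl-2-methylidene-3-[(1E)-3-methylbuta-1,3-dien-1-yl]-4-[(4,4,5,5-tetramethyl-1,3,2-dioxaborolan-2-yl)oxy]oct-6-enoate | CC1(C)OB(O[C@@H](C/C(C)=C/CO[Si](c2ccccc2)(c2ccccc2)C(C)(C)C)[C@H](C(=C)C(=O)OC(C)(C)C)/C=C/C(C)=C)OC1(C)C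
F3 | step 7 | tert-butyl (3S,4S,6E)-8-[(tert-butyldiphenylsilyl)oxy]-4-hydroxy-6-methyl-2-methylidene-3-[(1E)-3-methylbuta-1,3-dien-1-yl]oct-6-enoate | O[C@@H](C/C(C)=C/CO[Si](c1ccccc1)(c1ccccc1)C(C)(C)C)[C@H](C(=C)C(=O)OC(C)(C)C)/C=C/C(C)=C
F4 | step 2 | [1-(tert-butoxycarbonyl)ethenyl]bis(2-methylpropyl)alumane | C=C(C(=O)OC(C)(C)C)[Al](CC(C)C)CC(C)C
F5 | step 2 | diisobutylaluminium alkoxide of tert-butyl (4E)-3-hydroxy-6-methyl-2-methylidenehepta-4,6-dienoate | C=C(C)/C=C/C(O[Al](CC(C)C)CC(C)C)C(=C)C(=O)OC(C)(C)C
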